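**Retrosynthetic overview**

1. The strategy rests on ring A, an orsellinate. C1 with its ester carbon, C2 with its oxygen and C3 come from an acetoacetate that is already esterified by the secondary oxygen of hydroxybutyrate unit B1. C4 with its oxygen, C5 and C6 with its methyl group come from a crotonate.
2. Ring A is therefore cut at C1–C6 and C3–C4, back to (R)-pent-4-en-2-yl acetoacetate and tert-butyl crotonate. The terminal alkene stands for the B1 carboxyl group.
3. The two aliphatic ester bonds (B1 carboxyl to the ring C side-chain oxygen, B2 carboxyl to the ring D side-chain oxygen) are cut last and made through acyl chlorides. Each acid is released from a pent-4-en-2-yl ester by alkene cleavage only after its aryl ester exists.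
4. Rings C and D are not constructed. Both come from 1,3-bis(benzyloxy)-5-bromobenzene and (R)-propylene oxide through one arylpropanol. Ring C gains its carboxyl by bromination, lithiation and CO2, and its crowded ester by Mitsunobu inversion of (S)-pent-4-en-2-ol.
5. Ring A is the only ring formed (step 2) and is aromatised in step 3. Six benzyl ethers are removed by hydrogenolysis at the end.

Key step: step 2

Remark: 8 is written as the triketo tautomer; it is expected as a mixture of enol forms and of diastereomers at ring carbons C1 and C6, all of which converge on 9.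

**Route**

Step 1
Reactants: 1 (R)-pent-4-en-2-ol; 2 2,2,6-trimethyl-4H-1,3-dioxin-4-one
Product: 4 (R)-pent-4-en-2-yl 3-oxobutanoate, via acetylketene 3 (not isolated)
Conditions: xylenes, 130 °C, pressure tube
Reagents that add atoms: none
Why: Thermal retro-[4+2] cleavage of the dioxinone releases acetone and acetylketene 3, which the secondary alcohol traps as the β-keto ester (acylketene acetoacetylation) without touching the carbinol centre.

Step 2
Reactants: 4 (R)-pent-4-en-2-yl 3-oxobutanoate; 5 tert-butyl (E)-but-2-enoate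
Product: 8 (R)-pent-4-en-2-yl 6-methyl-2,4-dioxocyclohexane-1-carboxylate, via Michael adduct 6 (not isolated), via potassium diketonate 7 (not isolated)
Conditions: KOtBu (1.1 equiv), t-BuOH/THF, 70 °C; then 1 M aq. HCl, 0 °C
Reagents that add atoms: none
Why: The potassium enolate of 4 adds to the β-carbon of 5 in a Michael reaction (bond C1–C6) to give 6, proton exchange through t-BuOH moves the negative charge to the acetyl methyl group, and this carbon attacks the tert-butyl ester carbonyl with loss of tert-butoxide (bond C3–C4), the dione being held as the diketonate 7 until acid releases 8. The closest known reaction type is the alkoxide-mediated Michael–Dieckmann condensation of alkyl acetoacetates with alkyl crotonates to 6-methyl-2,4-dioxocyclohexane-1-carboxylates. Ring A closes in a 6-exo-trig Claisen (Dieckmann) mode, and every other intramolecular acylation open to 6 would give a four-membered ring. The new stereocentres at C1 and C6 are formed without control and need none, because both carbons become sp2 in step 3, while the (R)-carbinol carbon carries no acidic hydrogen and is not touched. The selectivity needed is between the two ester groups: tert-butoxide is the only alkoxide in the flask, as base and as leaving group, and is too hindered to exchange with the secondary ester, which is also deactivated as an enolate in 4 and 7. The terminal alkene is inert to the base and takes the place of the B1 carboxyl group, which as a β-acyloxy ester would be lost by elimination.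

Step 3
Reactants: 8 (R)-pent-4-en-2-yl 6-methyl-2,4-dioxocyclohexane-1-carboxylate
Product: 9 (R)-pent-4-en-2-yl 2,4-dihydroxy-6-methylbenzoate
Conditions: I2 (20 mol%), DMSO, 80 °C, open vessel
Reagents that add atoms: none
Why: Iodine-catalysed oxidative aromatisation, in which α-iodination of the enolised dione and loss of HI give the dienone tautomer of the resorcinol while DMSO reoxidises HI to I2; iodine adds to an isolated terminal alkene only reversibly, so the alkene should survive.

Step 4
Reactants: 9 (R)-pent-4-en-2-yl 2,4-dihydroxy-6-methylbenzoate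
Product: 10 (R)-pent-4-en-2-yl 2,4-bis(benzyloxy)-6-methylbenzoate
Conditions: BnBr (2.6 equiv), K2CO3, DMF, 60 °C
Reagents that add atoms: benzyl bromide BrCc1ccccc1
Why: Williamson etherification of both phenols (the chelated 2-hydroxyl needs the warm DMF), carbonate being too weak to harm the crowded aryl ester or the alkene.

Step 5
Reactants: 10 (R)-pent-4-en-2-yl 2,4-bis(benzyloxy)-6-methylbenzoate
Product: 12 (R)-4-oxobutan-2-yl 2,4-bis(benzyloxy)-6-methylbenzoate, via vicinal diol 11 (not isolated)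
Conditions: OsO4 (2 mol%), NaIO4 (4 equiv), 2,6-lutidine, 1,4-dioxane/H2O, rt
Reagents that add atoms: osmium tetroxide O=[Os](=O)(=O)=O; sodium periodate [Na+].[O-]I(=O)(=O)=O
Why: Lemieux–Johnson cleavage, in which catalytic OsO4 dihydroxylates only the isolated alkene and periodate cleaves diol 11 to the aldehyde, leaving benzyl ethers and the electron-rich arene alone; the β-aroyloxy aldehyde is taken on crude.

Step 6
Reactants: 12 (R)-4-oxobutan-2-yl 2,4-bis(benzyloxy)-6-methylbenzoate
Product: 13 (R)-3-{[2,4-bis(benzyloxy)-6-methylbenzoyl]oxy}butanoic acid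
Conditions: NaClO2, NaH2PO4, 2-methyl-2-butene, t-BuOH/H2O, 0 °C → rt
Reagents that add atoms: sodium chlorite [Na+].[O-]Cl=O
Why: Pinnick oxidation in a weakly acidic buffer converts the aldehyde to the acid without base-induced β-elimination of the aroyloxy group, and 2-methyl-2-butene scavenges HOCl so the arene is not chlorinated.

Step 7
Reactants: 14 1,3-bis(benzyloxy)-5-bromobenzene; 15 (R)-2-methyloxirane
Product: 17 (R)-1-[3,5-bis(benzyloxy)phenyl]propan-2-ol, via arylmagnesium bromide 16 (not isolated)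
Conditions: Mg, THF, reflux; then CuI (10 mol%), 15, −30 → 0 °C; 1 M aq. HCl, 0 °C
Reagents that add atoms: none
Why: Copper-catalysed SN2 opening of the epoxide by the aryl Grignard reagent at the unsubstituted carbon leaves the stereocentre of (R)-propylene oxide unchanged, so the (R)-carbinol results.

Step 8
Reactants: 17 (R)-1-[3,5-bis(benzyloxy)phenyl]propan-2-ol
Product: 18 tert-butyl{[(R)-1-(3,5-bis(benzyloxy)phenyl)propan-2-yl]oxy}dimethylsilane
Conditions: TBSCl, imidazole, DMF, rt
Reagents that add atoms: tert-butyldimethylsilyl chloride CC(C)(C)[Si](C)(C)Cl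
Why: Imidazole-promoted silylation of the secondary alcohol gives an ether that tolerates the organolithium, Mitsunobu and oxidation steps and is later removed by fluoride.

Step 9
Reactants: 18 tert-butyl{[(R)-1-(3,5-bis(benzyloxy)phenyl)propan-2-yl]oxy}dimethylsilane
Product: 19 {[(R)-1-(3,5-bis(benzyloxy)-2-bromophenyl)propan-2-yl]oxy}(tert-butyl)dimethylsilane
Conditions: NBS (1.0 equiv), MeCN, 0 °C, dark
Reagents that add atoms: N-bromosuccinimide O=C1CCC(=O)N1Br
Why: Electrophilic aromatic bromination of a 3,5-dialkoxy-alkylbenzene goes next to the alkyl chain (para to one ether, ortho to the other; the two such positions are equivalent) and not to the more crowded carbon between the two ethers.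

Step 10
Reactants: 19 {[(R)-1-(3,5-bis(benzyloxy)-2-bromophenyl)propan-2-yl]oxy}(tert-butyl)dimethylsilane
Product: 21 2,4-bis(benzyloxy)-6-[(R)-2-{[tert-butyl(dimethyl)silyl]oxy}propyl]benzoic acid, via aryllithium 20 (not isolated)
Conditions: n-BuLi (1.1 equiv), THF, −78 °C, 10 min; CO2 (g), −78 °C → rt; cold 1 M aq. HCl to pH 3
Reagents that add atoms: carbon dioxide O=C=O
Why: Bromine–lithium exchange and carboxylation of the aryllithium with CO2, with the low temperature and immediate quench keeping the ortho-benzyloxy aryllithium from rearranging.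

Step 11
Reactants: 21 2,4-bis(benzyloxy)-6-[(R)-2-{[tert-butyl(dimethyl)silyl]oxy}propyl]benzoic acid; 22 (S)-pent-4-en-2-ol
Product: 23 (R)-pent-4-en-2-yl 2,4-bis(benzyloxy)-6-[(R)-2-{[tert-butyl(dimethyl)silyl]oxy}propyl]benzoate
Conditions: PPh3, DIAD, THF, 0 °C → rt
Reagents that add atoms: none
Why: Mitsunobu esterification, in which the hindered but acidic 2,6-disubstituted benzoate displaces the oxyphosphonium group of 22 by SN2, so the (S)-alcohol gives the (R)-ester by inversion and the crowded carbonyl never has to be attacked.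

Step 12
Reactants: 23 (R)-pent-4-en-2-yl 2,4-bis(benzyloxy)-6-[(R)-2-{[tert-butyl(dimethyl)silyl]oxy}propyl]benzoate
Product: 25 (R)-4-oxobutan-2-yl 2,4-bis(benzyloxy)-6-[(R)-2-{[tert-butyl(dimethyl)silyl]oxy}propyl]benzoate, via vicinal diol 24 (not isolated)
Conditions: OsO4 (2 mol%), NaIO4 (4 equiv), 2,6-lutidine, 1,4-dioxane/H2O, rt
Reagents that add atoms: osmium tetroxide O=[Os](=O)(=O)=O; sodium periodate [Na+].[O-]I(=O)(=O)=O
Why: Lemieux–Johnson cleavage of the terminal alkene as in step 5, the silyl ether, benzyl ethers and aryl ester being inert.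

Step 13
Reactants: 25 (R)-4-oxobutan-2-yl 2,4-bis(benzyloxy)-6-[(R)-2-{[tert-butyl(dimethyl)silyl]oxy}propyl]benzoate
Product: 26 (R)-3-({2,4-bis(benzyloxy)-6-[(R)-2-{[tert-butyl(dimethyl)silyl]oxy}propyl]benzoyl}oxy)butanoic acid
Conditions: NaClO2, NaH2PO4, 2-methyl-2-butene, t-BuOH/H2O, 0 °C → rt
Reagents that add atoms: sodium chlorite [Na+].[O-]Cl=O
Why: Pinnick oxidation as in step 6, mild enough for the secondary silyl ether and free of base that would eliminate the β-aroyloxy group.

Step 14
Reactants: 26 (R)-3-({2,4-bis(benzyloxy)-6-[(R)-2-{[tert-butyl(dimethyl)silyl]oxy}propyl]benzoyl}oxy)butanoic acid; 17 (R)-1-[3,5-bis(benzyloxy)phenyl]propan-2-ol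
Product: 28 (R)-1-[3,5-bis(benzyloxy)phenyl]propan-2-yl (R)-3-({2,4-bis(benzyloxy)-6-[(R)-2-{[tert-butyl(dimethyl)silyl]oxy}propyl]benzoyl}oxy)butanoate, via acyl chloride 27 (not isolated)
Conditions: 1-chloro-N,N,2-trimethylprop-1-en-1-amine (Ghosez reagent), CH2Cl2, 0 °C; then 17, pyridine, CH2Cl2, −40 → 0 °C
Reagents that add atoms: none
Why: Neutral acyl chloride formation with the α-chloroenamine and acylation of the secondary alcohol with pyridine as a weak base at low temperature, chosen to keep E1cB loss of the β-aroyloxy group small; both carbinol configurations are retained.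

Step 15
Reactants: 28 (R)-1-[3,5-bis(benzyloxy)phenyl]propan-2-yl (R)-3-({2,4-bis(benzyloxy)-6-[(R)-2-{[tert-butyl(dimethyl)silyl]oxy}propyl]benzoyl}oxy)butanoate
Product: 29 (R)-1-[3,5-bis(benzyloxy)phenyl]propan-2-yl (R)-3-({2,4-bis(benzyloxy)-6-[(R)-2-hydroxypropyl]benzoyl}oxy)butanoate
Conditions: HF·pyridine, THF/pyridine, 0 °C → rt
Reagents that add atoms: none
Why: Fluoride desilylation under buffered, weakly acidic conditions spares the esters and benzyl ethers and forms no alkoxide that could cyclise onto the neighbouring aryl ester.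

Step 16
Reactants: 13 (R)-3-{[2,4-bis(benzyloxy)-6-methylbenzoyl]oxy}butanoic acid; 29 (R)-1-[3,5-bis(benzyloxy)phenyl]propan-2-yl (R)-3-({2,4-bis(benzyloxy)-6-[(R)-2-hydroxypropyl]benzoyl}oxy)butanoate
Product: 31 hexa-O-benzyl Hansforester A, via acyl chloride 30 (not isolated)
Conditions: 1-chloro-N,N,2-trimethylprop-1-en-1-amine (Ghosez reagent), CH2Cl2, 0 °C; then 29, pyridine, CH2Cl2, −40 → 0 °C
Reagents that add atoms: none
Why: Acyl chloride esterification as in step 14, in which the cold, weakly basic medium should favour acylation of the free hydroxyl over both elimination in 30 and lactonisation of 29, with retention at every stereocentre.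

Step 17
Reactants: 31 hexa-O-benzyl Hansforester A
Product: 32 Hansforester A
Conditions: H2 (1 atm), 10% Pd/C, EtOAc/EtOH, rt
Reagents that add atoms: none
Why: Catalytic hydrogenolysis removes the six aryl benzyl ethers, while the four esters and their homobenzylic or aliphatic C–O bonds are not cleaved and no stereocentre is affected.

**Compound list**

1 | (R)-pent-4-en-2-ol | C[C@@H](O)CC=C | starting material
2 | 2,2,6-trimethyl-4H-1,3-dioxin-4-one | CC1=CC(=O)OC(C)(C)O1 | starting material
3 | acetylketene | CC(=O)C=C=O | intermediate (not isolated)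
4 | (R)-pent-4-en-2-yl 3-oxobutanoate | CC(=O)CC(=O)O[C@H](C)CC=C | intermediate
5 | tert-butyl (E)-but-2-enoate | C/C=C/C(=O)OC(C)(C)C | starting material
6 | 5-tert-butyl 1-[(R)-pent-4-en-2-yl] 2-acetyl-3-methylpentanedioate (Michael adduct, present as its potassium enolate) | CC(=O)C(C(C)CC(=O)OC(C)(C)C)C(=O)O[C@H](C)CC=C | intermediate (not isolated)
7 | potassium diketonate of 8 | [K+].CC1CC(=O)C=C([O-])C1C(=O)O[C@H](C)CC=C | intermediate (not isolated)
8 | (R)-pent-4-en-2-yl 6-methyl-2,4-dioxocyclohexane-1-carboxylate | CC1CC(=O)CC(=O)C1C(=O)O[C@H](C)CC=C | intermediate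
9 | (R)-pent-4-en-2-yl 2,4-dihydroxy-6-methylbenzoate | Cc1cc(O)cc(O)c1C(=O)O[C@H](C)CC=C | intermediate
10 | (R)-pent-4-en-2-yl 2,4-bis(benzyloxy)-6-methylbenzoate | Cc1cc(OCc2ccccc2)cc(OCc2ccccc2)c1C(=O)O[C@H](C)CC=C | intermediate
11 | (2R)-4,5-dihydroxypentan-2-yl 2,4-bis(benzyloxy)-6-methylbenzoate (both C4 epimers) | Cc1cc(OCc2ccccc2)cc(OCc2ccccc2)c1C(=O)O[C@H](C)CC(O)CO | intermediate (not isolated)
12 | (R)-4-oxobutan-2-yl 2,4-bis(benzyloxy)-6-methylbenzoate | Cc1cc(OCc2ccccc2)cc(OCc2ccccc2)c1C(=O)O[C@H](C)CC=O | intermediate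
13 | (R)-3-{[2,4-bis(benzyloxy)-6-methylbenzoyl]oxy}butanoic acid | Cc1cc(OCc2ccccc2)cc(OCc2ccccc2)c1C(=O)O[C@H](C)CC(=O)O | intermediate
14 | 1,3-bis(benzyloxy)-5-bromobenzene | Brc1cc(OCc2ccccc2)cc(OCc2ccccc2)c1 | starting material
15 | (R)-2-methyloxirane | C[C@@H]1CO1 | starting material
16 | [3,5-bis(benzyloxy)phenyl]magnesium bromide | Br[Mg]c1cc(OCc2ccccc2)cc(OCc2ccccc2)c1 | intermediate (not isolated)
17 | (R)-1-[3,5-bis(benzyloxy)phenyl]propan-2-ol | C[C@@H](O)Cc1cc(OCc2ccccc2)cc(OCc2ccccc2)c1 | intermediate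
18 | tert-butyl{[(R)-1-(3,5-bis(benzyloxy)phenyl)propan-2-yl]oxy}dimethylsilane | C[C@@H](O[Si](C)(C)C(C)(C)C)Cc1cc(OCc2ccccc2)cc(OCc2ccccc2)c1 | intermediate
19 | {[(R)-1-(3,5-bis(benzyloxy)-2-bromophenyl)propan-2-yl]oxy}(tert-butyl)dimethylsilane | C[C@@H](O[Si](C)(C)C(C)(C)C)Cc1cc(OCc2ccccc2)cc(OCc2ccccc2)c1Br | intermediate
20 | aryllithium from 19 (lithium in place of bromine) | C[C@@H](O[Si](C)(C)C(C)(C)C)Cc1cc(OCc2ccccc2)cc(OCc2ccccc2)c1[Li] | intermediate (not isolated)
21 | 2,4-bis(benzyloxy)-6-[(R)-2-{[tert-butyl(dimethyl)silyl]oxy}propyl]benzoic acid | C[C@@H](O[Si](C)(C)C(C)(C)C)Cc1cc(OCc2ccccc2)cc(OCc2ccccc2)c1C(=O)O | intermediate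
22 | (S)-pent-4-en-2-ol | C[C@H](O)CC=C | starting material
23 | (R)-pent-4-en-2-yl 2,4-bis(benzyloxy)-6-[(R)-2-{[tert-butyl(dimethyl)silyl]oxy}propyl]benzoate | C[C@@H](O[Si](C)(C)C(C)(C)C)Cc1cc(OCc2ccccc2)cc(OCc2ccccc2)c1C(=O)O[C@H](C)CC=C | intermediate
24 | (2R)-4,5-dihydroxypentan-2-yl 2,4-bis(benzyloxy)-6-[(R)-2-{[tert-butyl(dimethyl)silyl]oxy}propyl]benzoate (both C4 epimers) | C[C@@H](O[Si](C)(C)C(C)(C)C)Cc1cc(OCc2ccccc2)cc(OCc2ccccc2)c1C(=O)O[C@H](C)CC(O)CO | intermediate (not isolated)
25 | (R)-4-oxobutan-2-yl 2,4-bis(benzyloxy)-6-[(R)-2-{[tert-butyl(dimethyl)silyl]oxy}propyl]benzoate | C[C@@H](O[Si](C)(C)C(C)(C)C)Cc1cc(OCc2ccccc2)cc(OCc2ccccc2)c1C(=O)O[C@H](C)CC=O | intermediate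
26 | (R)-3-({2,4-bis(benzyloxy)-6-[(R)-2-{[tert-butyl(dimethyl)silyl]oxy}propyl]benzoyl}oxy)butanoic acid | C[C@@H](O[Si](C)(C)C(C)(C)C)Cc1cc(OCc2ccccc2)cc(OCc2ccccc2)c1C(=O)O[C@H](C)CC(=O)O | intermediate
27 | acyl chloride of 26 | C[C@@H](O[Si](C)(C)C(C)(C)C)Cc1cc(OCc2ccccc2)cc(OCc2ccccc2)c1C(=O)O[C@H](C)CC(=O)Cl | intermediate (not isolated)
28 | (R)-1-[3,5-bis(benzyloxy)phenyl]propan-2-yl (R)-3-({2,4-bis(benzyloxy)-6-[(R)-2-{[tert-butyl(dimethyl)silyl]oxy}propyl]benzoyl}oxy)butanoate | C[C@@H](O[Si](C)(C)C(C)(C)C)Cc1cc(OCc2ccccc2)cc(OCc2ccccc2)c1C(=O)O[C@H](C)CC(=O)O[C@H](C)Cc1cc(OCc2ccccc2)cc(OCc2ccccc2)c1 | intermediate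
29 | (R)-1-[3,5-bis(benzyloxy)phenyl]propan-2-yl (R)-3-({2,4-bis(benzyloxy)-6-[(R)-2-hydroxypropyl]benzoyl}oxy)butanoate | C[C@@H](O)Cc1cc(OCc2ccccc2)cc(OCc2ccccc2)c1C(=O)O[C@H](C)CC(=O)O[C@H](C)Cc1cc(OCc2ccccc2)cc(OCc2ccccc2)c1 | intermediate
30 | (R)-3-{[2,4-bis(benzyloxy)-6-methylbenzoyl]oxy}butanoyl chloride | Cc1cc(OCc2ccccc2)cc(OCc2ccccc2)c1C(=O)O[C@H](C)CC(=O)Cl | intermediate (not isolated)
31 | hexa-O-benzyl Hansforester A (all six phenols as benzyl ethers, all four carbinol centres R) | Cc1cc(OCc2ccccc2)cc(OCc2ccccc2)c1C(=O)O[C@H](C)CC(=O)O[C@H](C)Cc1cc(OCc2ccccc2)cc(OCc2ccccc2)c1C(=O)O[C@H](C)CC(=O)O[C@H](C)Cc1cc(OCc2ccccc2)cc(OCc2ccccc2)c1 | intermediate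
32 | Hansforester A | Cc1cc(O)cc(O)c1C(=O)O[C@H](C)CC(=O)O[C@H](C)Cc1cc(O)cc(O)c1C(=O)O[C@H](C)CC(=O)O[C@H](C)Cc1cc(O)cc(O)c1 | target

**Step count**

Total: 17 steps. Longest linear sequence: 11 steps (steps 7 to 17, from 14). The ring A branch (steps 1 to 6) joins at step 16.

**Steps most likely to fail**

Step 2. The Claisen closure onto the crowded tert-butyl ester may lag behind reversal of the conjugate addition and behind self-condensation of the crotonate through its γ-anion, so that open-chain material accumulates. The fallback makes the two ring bonds in the opposite order and sets out from 4. Its dianion (NaH, then n-BuLi, THF, 0 °C) would be acylated at the terminal carbon with (E)-N-methoxy-N-methylbut-2-enamide (C/C=C/C(=O)N(C)OC) at −78 °C to give (R)-pent-4-en-2-yl (E)-3,5-dioxooct-6-enoate F1, which forms bond C3–C4. KOtBu in t-BuOH/THF would then close bond C1–C6 by intramolecular 6-endo-trig Michael addition. Any reversible oxygen adduct should drain through the diketonate, and acidification returns the route at 8.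

Step 3. Iodination of the resorcinol ring of the product may consume the catalyst, or loss of HI from the α-iodo dione may be slow, so that dehydrogenation stalls. The fallback sets out from 8. Silylation (TMSCl, Et3N, CH2Cl2) would give (R)-pent-4-en-2-yl 6-methyl-2,4-bis[(trimethylsilyl)oxy]cyclohexa-1,3-diene-1-carboxylate F2. Pd(OAc)2 (1.1 equiv) in MeCN at rt would then effect a Saegusa–Ito dehydrosilylation: palladation at C1 and β-hydride loss from C6. Dilute acid work-up removes the remaining silyl group and the route is rejoined at 9.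

Step 16. Under the amine base the acyl chloride 30 may lose its β-aroyloxy group by elimination, and 29 may cyclise through its free hydroxyl onto the neighbouring aryl ester, both at the stage where the two partners are most valuable. The fallback changes the order of assembly so that this acylation is done early on an alcohol that can be used in excess, and the last union uses an alcohol that cannot cyclise. It sets out from 23.
- Desilylation (HF·pyridine, THF/pyridine) would give (R)-pent-4-en-2-yl 2,4-bis(benzyloxy)-6-[(R)-2-hydroxypropyl]benzoate F3.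
- An excess of F3 would be acylated with 30 (made from 13 as in step 16) to (R)-pent-4-en-2-yl 2,4-bis(benzyloxy)-6-{(R)-2-[((R)-3-{[2,4-bis(benzyloxy)-6-methylbenzoyl]oxy}butanoyl)oxy]propyl}benzoate F4.
- OsO4/NaIO4 cleavage would pass through the 4,5-dihydroxypentan-2-yl ester F5 to the 4-oxobutan-2-yl ester F6.
- Pinnick oxidation would give the ring A–B1–ring C–B2 carboxylic acid F7.
- The Ghosez reagent would convert F7 to its acyl chloride F8, which acylates an excess of 17 in pyridine/CH2Cl2 and returns the route at 31.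

**Further compounds**

F1 | step 2 | (R)-pent-4-en-2-yl (E)-3,5-dioxooct-6-enoate | C/C=C/C(=O)CC(=O)CC(=O)O[C@H](C)CC=C
F2 | step 3 | (R)-pent-4-en-2-yl 6-methyl-2,4-bis[(trimethylsilyl)oxy]cyclohexa-1,3-diene-1-carboxylate | CC1CC(O[Si](C)(C)C)=CC(O[Si](C)(C)C)=C1C(=O)O[C@H](C)CC=C
F3 | step 16 | (R)-pent-4-en-2-yl 2,4-bis(benzyloxy)-6-[(R)-2-hydroxypropyl]benzoate | C[C@@H](O)Cc1cc(OCc2ccccc2)cc(OCc2ccccc2)c1C(=O)O[C@H](C)CC=C
F4 | step 16 | (R)-pent-4-en-2-yl 2,4-bis(benzyloxy)-6-{(R)-2-[((R)-3-{[2,4-bis(benzyloxy)-6-methylbenzoyl]oxy}butanoyl)oxy]propyl}benzoate | Cc1cc(OCc2ccccc2)cc(OCc2ccccc2)c1C(=O)O[C@H](C)CC(=O)O[C@H](C)Cc1cc(OCc2ccccc2)cc(OCc2ccccc2)c1C(=O)O[C@H](C)CC=C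
F5 | step 16 | (2R)-4,5-dihydroxypentan-2-yl ester corresponding to F4 (both C4 epimers) | Cc1cc(OCc2ccccc2)cc(OCc2ccccc2)c1C(=O)O[C@H](C)CC(=O)O[C@H](C)Cc1cc(OCc2ccccc2)cc(OCc2ccccc2)c1C(=O)O[C@H](C)CC(O)CO
F6 | step 16 | (R)-4-oxobutan-2-yl ester corresponding to F4 | Cc1cc(OCc2ccccc2)cc(OCc2ccccc2)c1C(=O)O[C@H](C)CC(=O)O[C@H](C)Cc1cc(OCc2ccccc2)cc(OCc2ccccc2)c1C(=O)O[C@H](C)CC=O
F7 | step 16 | (R)-3-[(2,4-bis(benzyloxy)-6-{(R)-2-[((R)-3-{[2,4-bis(benzyloxy)-6-methylbenzoyl]oxy}butanoyl)oxy]propyl}benzoyl)oxy]butanoic acid | Cc1cc(OCc2ccccc2)cc(OCc2ccccc2)c1C(=O)O[C@H](C)CC(=O)O[C@H](C)Cc1cc(OCc2ccccc2)cc(OCc2ccccc2)c1C(=O)O[C@H](C)CC(=O)O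
F8 | step 16 | acyl chloride of F7 | Cc1cc(OCc2ccccc2)cc(OCc2ccccc2)c1C(=O)O[C@H](C)CC(=O)O[C@H](C)Cc1cc(OCc2ccccc2)cc(OCc2ccccc2)c1C(=O)O[C@H](C)CC(=O)Cl
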